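**Retrosynthetic overview**
1. Last events: acetylation and desilylation, decarboxylative methylenation, and 7-exo opening of an (11R,12S)-epoxide (from a Z C11=C12 alkene) by a C15 malonic acid; the ε-lactone (C16–O–C12) is the last ring formed.
2. C1 comes from an asymmetric Michael addition of malonate to a 14-membered C1=C2 enone closed by ring-closing metathesis; C3 (hydride) and C8 (methyl) are set by chelation to the oxolane oxygen.
3. C9–C10 comes from alkylation of a C8 β-keto sulfone with a (Z)-allylic bromide; the β-keto sulfone comes from opening a bicyclic lactone (3,8-dioxabicyclo[3.2.1]octan-2-one) with LiCH2SO2Ph.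
4. Enabling feature: on the oxolane ring O–C4–C5–C6–C7 the two exocyclic carbons C3 (on C4) and C8 (on C7) are cis and both carry oxygen. O3 and C8 can therefore be tied as a temporary lactone bridge C3–O–C8(=O), which makes C4 and C7 the termini of a six-membered carbonyl ylide and C5–C6 a two-carbon dipolarophile; a C3 methyl carbinol from (R)-lactate relays the absolute configuration.
5. Ring order: 1,4-dioxanone and oxolane together in one step, then the lactone bridge is cut, then the 14-membered carbocycle, then the ε-lactone.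

Key step: step 4

Remark: cembrane numbering is used throughout (C1 = ring CH carrying C15; C3 and C11 = acetoxy carbons; C4 = oxolane C–Me; C5, C6 = oxolane CH2; C7 = oxolane CH; C8 = C(Me)OH; C12 = C(Me)–O of the lactone; C15/C16/C17 = α-carbon, carbonyl and exocyclic CH2 of the lactone). The target read from its SMILES is (1R,3S,4R,7S,8R,11R,12R).

**Step 1**
Reactants: 1 methyl (2R)-2-hydroxypropanoate
Product: 2 (2R)-2-hydroxy-N-methoxy-N-methylpropanamide
Conditions: MeNHOMe·HCl, i-PrMgCl, THF, −20 to 0 °C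
Reagents that add atoms: N,O-dimethylhydroxylamine hydrochloride, CNOC.Cl
Why: Aminolysis of the ester by the chloromagnesium amide (Weinreb amide formation) only deprotonates the hydroxyl, so the carbinol centre is untouched.

**Step 2**
Reactants: 2 (2R)-2-hydroxy-N-methoxy-N-methylpropanamide
Product: 3 (3R)-3-hydroxybutan-2-one
Conditions: MeMgBr (2.2 equiv), THF, 0 °C; aq. NH4Cl; used as a solution
Reagents that add atoms: methylmagnesium bromide, C[Mg]Br
Why: The magnesium chelate of the Weinreb amide collapses to the methyl ketone only on work-up (Weinreb ketone synthesis), so one methyl group is added and the stereocentre is kept.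

**Step 3**
Reactants: 3 (3R)-3-hydroxybutan-2-one
Product: 5 (2R)-3-oxobutan-2-yl 2-diazoacetate, via tosylhydrazone ester 4 (not isolated)
Conditions: TsNHN=CHCOCl, PhNMe2, CH2Cl2, 0 °C; then Et3N, 0 °C
Reagents that add atoms: glyoxylic acid chloride p-toluenesulfonylhydrazone, Cc1ccc(cc1)S(=O)(=O)NN=CC(Cl)=O
Why: O-acylation followed by base-induced loss of p-toluenesulfinate from the tosylhydrazone (Bamford–Stevens-type diazo formation) is the standard one-flask route from an alcohol to its diazoacetate, and the short exposure to Et3N at 0 °C should spare the α-acyloxy ketone centre.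

**Step 4**
Reactants: 5 (2R)-3-oxobutan-2-yl 2-diazoacetate; 6 (E)-1,2-bis(phenylsulfonyl)ethene
Product: 8 4,5-dimethyl-6,7-bis(phenylsulfonyl)-3,8-dioxabicyclo[3.2.1]octan-2-one, via carbonyl ylide 7 (not isolated)
Conditions: Rh2(OAc)4 (1 mol %), 6 (2 equiv), CH2Cl2, 40 °C, 5 added over 8 h
Reagents that add atoms: none
Why: Proposed new method: Rh2(OAc)4 expels N2 from 5 to give a rhodium carbene whose carbon (C7) is attacked, through the s-cis ester rotamer, by the ketone oxygen, and the resulting carbonyl ylide 7 (C4=O(+)–C7(−)) adds across the strongly electron-poor alkene 6 in a concerted, suprafacial [3+2] cycloaddition that makes the C4–C5 and C6–C7 bonds together. The closest known reaction type is the Rh2(OAc)4-catalysed tandem carbonyl-ylide formation/1,3-dipolar cycloaddition of 1-diazoalkane-2,5-diones, where the tether is all-carbon; a tether running through the ester oxygen of a diazoacetate is not an established substrate class, but capture of diazoacetate carbenes by groups on the alkoxy side (allylic C=C, γ-C–H) shows that the required rotamer is reachable. The temporary 1,4-dioxan-2-one ring closes by intramolecular O-to-carbene bond formation (six-membered ylide), and the oxolane ring closes by the intermolecular cycloaddition across the two ylide termini. C4 and C7 must come out cis on the oxolane because both lie in the planar ylide that is bridged on one face, and their absolute configuration is controlled by C3: its methyl group avoids the in-plane C4 methyl (allylic strain), stands pseudo-axial and blocks that face, so 6 adds anti to it. The step needs chemoselectivity for intramolecular ylide formation over carbene dimerisation (slow addition of 5 into excess 6) and fast trapping of the ylide before proton transfer (highly reactive dipolarophile); it needs no regio- or endo/exo control, since both sulfonyl-bearing carbons become CH2 in steps 5 and 6.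

**Step 5**
Reactants: 8 4,5-dimethyl-6,7-bis(phenylsulfonyl)-3,8-dioxabicyclo[3.2.1]octan-2-one
Product: 9 (1S,4R,5R)-4,5-dimethyl-3,8-dioxabicyclo[3.2.1]oct-6-en-2-one
Conditions: Na(Hg) (sodium amalgam, 6 %), Na2HPO4, THF/MeOH 10:1, −20 °C
Reagents that add atoms: none
Why: Two-electron reduction of the vicinal bis-sulfone expels both sulfinates (Julia-type reductive elimination), the β-sulfinate leaving far faster than the β-alkoxy bridge, so the C5=C6 alkene should form without opening the oxolane.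

**Step 6**
Reactants: 9 (1S,4R,5R)-4,5-dimethyl-3,8-dioxabicyclo[3.2.1]oct-6-en-2-one
Product: 10 (1S,4R,5R)-4,5-dimethyl-3,8-dioxabicyclo[3.2.1]octan-2-one
Conditions: H2 (1 atm), Pd/C, EtOAc, rt
Reagents that add atoms: none
Why: Catalytic hydrogenation of the strained disubstituted alkene turns C5 and C6 into the CH2–CH2 unit of the target and creates no stereocentre.

**Step 7**
Reactants: 11 hex-5-en-1-yne
Product: 12 ethyl hept-6-en-2-ynoate
Conditions: n-BuLi, THF, −78 °C; ClCO2Et, −78 to 0 °C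
Reagents that add atoms: ethyl chloroformate, CCOC(Cl)=O
Why: C-acylation of the lithium acetylide with the chloroformate (acetylide carboxylation) gives the ynoate that holds C10 to C14 and C1.

**Step 8**
Reactants: 12 ethyl hept-6-en-2-ynoate
Product: 13 ethyl (2Z)-3-methylhepta-2,6-dienoate
Conditions: Me2CuLi, THF, −78 °C; MeOH then aq. NH4Cl at −78 °C
Reagents that add atoms: lithium dimethylcuprate, [Li+].C[Cu-]C
Why: Syn carbocupration of the ynoate and protonation of the vinylcopper with retention (cuprate conjugate addition to an alkynoate) place the new methyl cis to H-11, that is C10 cis to C13, which fixes the Z geometry of C11=C12.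

**Step 9**
Reactants: 13 ethyl (2Z)-3-methylhepta-2,6-dienoate
Product: 14 (2Z)-3-methylhepta-2,6-dien-1-ol
Conditions: i-Bu2AlH (2.2 equiv), CH2Cl2, −78 to 0 °C
Reagents that add atoms: none
Why: i-Bu2AlH reduces the conjugated ester to the allylic alcohol (1,2-reduction) without touching the alkene geometry.

**Step 10**
Reactants: 14 (2Z)-3-methylhepta-2,6-dien-1-ol
Product: 15 (2Z)-1-bromo-3-methylhepta-2,6-diene
Conditions: CBr4, PPh3, CH2Cl2, 0 °C
Reagents that add atoms: carbon tetrabromide, BrC(Br)(Br)Br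
Why: The Appel reaction converts the primary allylic alcohol into the bromide under neutral conditions that should not isomerise the Z alkene.

**Step 11**
Reactants: 10 (1S,4R,5R)-4,5-dimethyl-3,8-dioxabicyclo[3.2.1]octan-2-one; 16 methyl phenyl sulfone
Product: 17 1-[(2S,5R)-5-[(1R)-1-hydroxyethyl]-5-methyloxolan-2-yl]-2-(phenylsulfonyl)ethan-1-one
Conditions: 16 (2.3 equiv), n-BuLi (2.2 equiv), THF, −78 °C; then 10, −78 to −40 °C; aq. NH4Cl
Reagents that add atoms: none
Why: The lithiated sulfone opens the lactone bridge by acyl substitution (Claisen-type condensation) and the β-keto sulfone is deprotonated at once, which prevents a second addition, brings in C9 and releases the C3 carbinol.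

**Step 12**
Reactants: 17 1-[(2S,5R)-5-[(1R)-1-hydroxyethyl]-5-methyloxolan-2-yl]-2-(phenylsulfonyl)ethan-1-one; 15 (2Z)-1-bromo-3-methylhepta-2,6-diene
Product: 18 (4Z)-1-[(2S,5R)-5-[(1R)-1-hydroxyethyl]-5-methyloxolan-2-yl]-5-methyl-2-(phenylsulfonyl)nona-4,8-dien-1-one
Conditions: K2CO3, Bu4NI (cat.), acetone, rt
Reagents that add atoms: none
Why: The soft β-keto sulfone enolate is C-alkylated by the primary allylic bromide (SN2), forming the C9–C10 bond; the new C9 centre is removed in step 13.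

**Step 13**
Reactants: 18 (4Z)-1-[(2S,5R)-5-[(1R)-1-hydroxyethyl]-5-methyloxolan-2-yl]-5-methyl-2-(phenylsulfonyl)nona-4,8-dien-1-one
Product: 19 (4Z)-1-[(2S,5R)-5-[(1R)-1-hydroxyethyl]-5-methyloxolan-2-yl]-5-methylnona-4,8-dien-1-one
Conditions: SmI2 (2.5 equiv), THF/MeOH, −78 °C
Reagents that add atoms: none
Why: Electron transfer from SmI2 to the α-sulfonyl ketone cleaves the C9–S bond (reductive desulfonylation) and the samarium enolate, which forms towards C9 and not C7, is protonated to the ketone.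

**Step 14**
Reactants: 19 (4Z)-1-[(2S,5R)-5-[(1R)-1-hydroxyethyl]-5-methyloxolan-2-yl]-5-methylnona-4,8-dien-1-one
Product: 20 (2R,5Z)-2-[(2S,5R)-5-[(1R)-1-hydroxyethyl]-5-methyloxolan-2-yl]-6-methyldeca-5,9-dien-2-ol
Conditions: MeMgBr (4 equiv), CH2Cl2/Et2O, −78 °C
Reagents that add atoms: methylmagnesium bromide, C[Mg]Br
Why: Magnesium bridges the C8 carbonyl and the oxolane oxygen, and methyl adds to the face of this five-membered chelate that carries H-7 rather than C6 (chelation-controlled Grignard addition), which should give the (8R) tertiary alcohol.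

**Step 15**
Reactants: 20 (2R,5Z)-2-[(2S,5R)-5-[(1R)-1-hydroxyethyl]-5-methyloxolan-2-yl]-6-methyldeca-5,9-dien-2-ol
Product: 21 1-[(2R,5S)-5-[(2R,5Z)-2-hydroxy-6-methyldeca-5,9-dien-2-yl]-2-methyloxolan-2-yl]ethan-1-one
Conditions: Dess–Martin periodinane, NaHCO3, CH2Cl2, rt
Reagents that add atoms: none
Why: Dess–Martin oxidation turns the secondary C3 carbinol, whose relay task is finished, into the methyl ketone, while the tertiary C8 alcohol cannot react.

**Step 16**
Reactants: 21 1-[(2R,5S)-5-[(2R,5Z)-2-hydroxy-6-methyldeca-5,9-dien-2-yl]-2-methyloxolan-2-yl]ethan-1-one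
Product: 23 1-[(2R,5S)-5-[(2R,5Z)-2-hydroxy-6-methyldeca-5,9-dien-2-yl]-2-methyloxolan-2-yl]prop-2-en-1-one, via Mannich base 22 (not isolated)
Conditions: (CH2O)n, N-methylanilinium trifluoroacetate, THF, reflux
Reagents that add atoms: formaldehyde (as paraformaldehyde), C=O
Why: The ketone can enolise only towards C2 because C4 is quaternary, so a Mannich reaction followed by loss of N-methylaniline (α-methylenation of a ketone) gives the vinyl ketone.

**Step 17**
Reactants: 23 1-[(2R,5S)-5-[(2R,5Z)-2-hydroxy-6-methyldeca-5,9-dien-2-yl]-2-methyloxolan-2-yl]prop-2-en-1-one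
Product: 24 (1E,4R,7S,8R,11Z)-8-hydroxy-4,8,12-trimethyl-4,7-epoxycyclotetradeca-1,11-dien-3-one
Conditions: second-generation Grubbs catalyst (10 mol %), CH2Cl2 (0.5 mM), 40 °C
Reagents that add atoms: none
Why: Ring-closing metathesis between the terminal C1 alkene (initiation site) and the vinyl ketone releases ethene and closes the 14-membered ring as the conjugated E enone, the trisubstituted C11=C12 bond being too hindered to take part.

**Step 18**
Reactants: 24 (1E,4R,7S,8R,11Z)-8-hydroxy-4,8,12-trimethyl-4,7-epoxycyclotetradeca-1,11-dien-3-one; 25 diallyl malonate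
Product: 26 diallyl 2-[(1R,4R,7S,8R,11Z)-8-hydroxy-4,8,12-trimethyl-3-oxo-4,7-epoxycyclotetradec-11-en-1-yl]propanedioate
Conditions: La(O-i-Pr)3 (10 mol %), linked-BINOL (10 mol %, enantiomer that gives the required C1 configuration), THF, 0 °C to rt
Reagents that add atoms: none
Why: The lanthanum BINOLate binds the enone and the malonate enolate and delivers the nucleophile to one face of C1 (catalytic asymmetric Michael addition), so the ligand controls the (1R) centre.

**Step 19**
Reactants: 26 diallyl 2-[(1R,4R,7S,8R,11Z)-8-hydroxy-4,8,12-trimethyl-3-oxo-4,7-epoxycyclotetradec-11-en-1-yl]propanedioate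
Product: 27 diallyl 2-[(1R,3S,4R,7S,8R,11Z)-3,8-dihydroxy-4,8,12-trimethyl-4,7-epoxycyclotetradec-11-en-1-yl]propanedioate
Conditions: Zn(BH4)2, Et2O, −30 °C
Reagents that add atoms: none
Why: Zinc chelates the C3 carbonyl and the oxolane oxygen, and hydride attacks the chelate from the side of the C4 methyl group rather than the ring CH2 (chelation-controlled reduction), which should give the (3S) alcohol.

**Step 20**
Reactants: 27 diallyl 2-[(1R,3S,4R,7S,8R,11Z)-3,8-dihydroxy-4,8,12-trimethyl-4,7-epoxycyclotetradec-11-en-1-yl]propanedioate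
Product: 28 diallyl 2-[(1R,3S,4R,7S,8R,11Z)-3-acetoxy-8-hydroxy-4,8,12-trimethyl-4,7-epoxycyclotetradec-11-en-1-yl]propanedioate
Conditions: Ac2O, pyridine, DMAP (cat.), CH2Cl2, 0 °C
Reagents that add atoms: acetic anhydride, CC(=O)OC(C)=O
Why: DMAP-catalysed acetylation of the only secondary hydroxyl installs the C3 acetate of the target and stops O3 from lactonising onto the malonate, while the tertiary C8 hydroxyl does not react.

**Step 21**
Reactants: 28 diallyl 2-[(1R,3S,4R,7S,8R,11Z)-3-acetoxy-8-hydroxy-4,8,12-trimethyl-4,7-epoxycyclotetradec-11-en-1-yl]propanedioate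
Product: 29 diallyl 2-[(1R,3S,4R,7S,8R,11Z)-3-acetoxy-4,8,12-trimethyl-8-(triethylsilyloxy)-4,7-epoxycyclotetradec-11-en-1-yl]propanedioate
Conditions: Et3SiOTf, 2,6-lutidine, CH2Cl2, −78 to 0 °C
Reagents that add atoms: triethylsilyl trifluoromethanesulfonate, CC[Si](CC)(CC)OS(=O)(=O)C(F)(F)F
Why: Silylation of the tertiary C8 hydroxyl (silyl ether formation) keeps it from opening the epoxide made in step 22 in a six-membered mode.

**Step 22**
Reactants: 29 diallyl 2-[(1R,3S,4R,7S,8R,11Z)-3-acetoxy-4,8,12-trimethyl-8-(triethylsilyloxy)-4,7-epoxycyclotetradec-11-en-1-yl]propanedioate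
Product: 30 diallyl 2-[(1R,3S,4R,7S,8R,11R,12S)-3-acetoxy-4,8,12-trimethyl-8-(triethylsilyloxy)-4,7:11,12-diepoxycyclotetradecan-1-yl]propanedioate
Conditions: D-fructose-derived Shi ketone (30 mol %), Oxone (KHSO5), K2CO3, Bu4NHSO4, MeCN/(MeO)2CH2/aq. buffer pH 10.5, 0 °C
Reagents that add atoms: potassium peroxymonosulfate, [K+].[O-]S(=O)(=O)OO
Why: The chiral dioxirane epoxidises the electron-rich trisubstituted C11=C12 bond through a spiro transition state (Shi epoxidation) in which the trans pair C10/C12-methyl is read like a trans alkene, which should give the (11R,12S)-epoxide, while the monosubstituted allyl ester alkenes react too slowly to compete.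

**Step 23**
Reactants: 30 diallyl 2-[(1R,3S,4R,7S,8R,11R,12S)-3-acetoxy-4,8,12-trimethyl-8-(triethylsilyloxy)-4,7:11,12-diepoxycyclotetradecan-1-yl]propanedioate
Product: 32 15-carboxy-15,17-dihydro-11-O-deacetyl-8-O-triethylsilylquerciformolide C, via malonic acid 31 (not isolated)
Conditions: Pd(PPh3)4 (5 mol %), pyrrolidine (2.2 equiv), THF, 0 °C; acid wash; then CSA (0.2 equiv), CH2Cl2, rt
Reagents that add atoms: none
Why: Allyl transfer to pyrrolidine through π-allylpalladium frees the malonic acid, one carboxyl of which opens the protonated epoxide at the tertiary carbon C12 with inversion (7-exo acid-catalysed epoxide opening), which sets (12R), releases the (11R) hydroxyl and closes the ε-lactone.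

**Step 24**
Reactants: 32 15-carboxy-15,17-dihydro-11-O-deacetyl-8-O-triethylsilylquerciformolide C
Product: 34 11-O-deacetyl-8-O-triethylsilylquerciformolide C, via aminomethyl acid 33 (not isolated)
Conditions: aq. CH2O, Et2NH, THF, rt; then NaOAc, AcOH, 70 °C
Reagents that add atoms: formaldehyde, C=O
Why: The α-carboxy lactone undergoes a Mannich reaction at C15 and the β-amino acid then loses CO2 and diethylamine (decarboxylative Mannich methylenation), giving the exocyclic C15=C17 bond without touching C1.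

**Step 25**
Reactants: 34 11-O-deacetyl-8-O-triethylsilylquerciformolide C
Product: 35 8-O-triethylsilylquerciformolide C
Conditions: Ac2O, pyridine, DMAP, CH2Cl2, rt
Reagents that add atoms: acetic anhydride, CC(=O)OC(C)=O
Why: DMAP-catalysed acetylation of the secondary C11 hydroxyl completes the diacetate while the silyl ether covers C8.

**Step 26**
Reactants: 35 8-O-triethylsilylquerciformolide C
Product: 36 querciformolide C
Conditions: HF·pyridine, THF, 0 °C to rt
Reagents that add atoms: none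
Why: Fluoride cleaves the tertiary silyl ether under mildly acidic conditions (desilylation), which should release the C8 hydroxyl without acyl migration or addition to the α-methylene lactone.

**Compound list**
1 | methyl (2R)-2-hydroxypropanoate | C[C@@H](O)C(=O)OC | starting material
2 | (2R)-2-hydroxy-N-methoxy-N-methylpropanamide | C[C@@H](O)C(=O)N(C)OC | intermediate
3 | (3R)-3-hydroxybutan-2-one | C[C@@H](O)C(C)=O | intermediate
4 | (2R)-3-oxobutan-2-yl 2-[2-(4-methylphenylsulfonyl)hydrazinylidene]acetate | C[C@@H](OC(=O)C=NNS(=O)(=O)c1ccc(C)cc1)C(C)=O | intermediate (not isolated)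
5 | (2R)-3-oxobutan-2-yl 2-diazoacetate | C[C@@H](OC(=O)C=[N+]=[N-])C(C)=O | intermediate
6 | (E)-1,2-bis(phenylsulfonyl)ethene | O=S(=O)(/C=C/S(=O)(=O)c1ccccc1)c1ccccc1 | starting material
7 | (6R)-5,6-dimethyl-2-oxo-6H-1,4-dioxin-4-ium-3-ide (cyclic carbonyl ylide, C4=O(+)–C7(−)) | C[C@H]1OC(=O)[CH-][O+]=C1C | intermediate (not isolated)
8 | 4,5-dimethyl-6,7-bis(phenylsulfonyl)-3,8-dioxabicyclo[3.2.1]octan-2-one; C1, C4 and C5 arranged as in 10, sulfonyl groups trans (both trans isomers; these two centres are left open in the SMILES because step 5 destroys them) | C[C@H]1OC(=O)[C@@H]2C(S(=O)(=O)c3ccccc3)C(S(=O)(=O)c3ccccc3)[C@@]1(C)O2 | intermediate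
9 | (1S,4R,5R)-4,5-dimethyl-3,8-dioxabicyclo[3.2.1]oct-6-en-2-one | C[C@H]1OC(=O)[C@@H]2C=C[C@@]1(C)O2 | intermediate
10 | (1S,4R,5R)-4,5-dimethyl-3,8-dioxabicyclo[3.2.1]octan-2-one | C[C@H]1OC(=O)[C@@H]2CC[C@@]1(C)O2 | intermediate
11 | hex-5-en-1-yne | C#CCCC=C | starting material
12 | ethyl hept-6-en-2-ynoate | CCOC(=O)C#CCCC=C | intermediate
13 | ethyl (2Z)-3-methylhepta-2,6-dienoate | CCOC(=O)/C=C(/C)CCC=C | intermediate
14 | (2Z)-3-methylhepta-2,6-dien-1-ol | OC/C=C(/C)CCC=C | intermediate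
15 | (2Z)-1-bromo-3-methylhepta-2,6-diene | BrC/C=C(/C)CCC=C | intermediate
16 | methyl phenyl sulfone | CS(=O)(=O)c1ccccc1 | starting material
17 | 1-[(2S,5R)-5-[(1R)-1-hydroxyethyl]-5-methyloxolan-2-yl]-2-(phenylsulfonyl)ethan-1-one | C[C@@H](O)[C@@]1(C)CC[C@H](O1)C(=O)CS(=O)(=O)c1ccccc1 | intermediate
18 | (4Z)-1-[(2S,5R)-5-[(1R)-1-hydroxyethyl]-5-methyloxolan-2-yl]-5-methyl-2-(phenylsulfonyl)nona-4,8-dien-1-one (both epimers at the sulfonyl carbon) | C[C@@H](O)[C@@]1(C)CC[C@H](O1)C(=O)C(C/C=C(/C)CCC=C)S(=O)(=O)c1ccccc1 | intermediate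
19 | (4Z)-1-[(2S,5R)-5-[(1R)-1-hydroxyethyl]-5-methyloxolan-2-yl]-5-methylnona-4,8-dien-1-one | C[C@@H](O)[C@@]1(C)CC[C@H](O1)C(=O)CC/C=C(/C)CCC=C | intermediate
20 | (2R,5Z)-2-[(2S,5R)-5-[(1R)-1-hydroxyethyl]-5-methyloxolan-2-yl]-6-methyldeca-5,9-dien-2-ol | C[C@@H](O)[C@@]1(C)CC[C@H](O1)[C@](C)(O)CC/C=C(/C)CCC=C | intermediate
21 | 1-[(2R,5S)-5-[(2R,5Z)-2-hydroxy-6-methyldeca-5,9-dien-2-yl]-2-methyloxolan-2-yl]ethan-1-one | CC(=O)[C@@]1(C)CC[C@H](O1)[C@](C)(O)CC/C=C(/C)CCC=C | intermediate
22 | 1-[(2R,5S)-5-[(2R,5Z)-2-hydroxy-6-methyldeca-5,9-dien-2-yl]-2-methyloxolan-2-yl]-3-[methyl(phenyl)amino]propan-1-one | CN(CCC(=O)[C@@]1(C)CC[C@H](O1)[C@](C)(O)CC/C=C(/C)CCC=C)c1ccccc1 | intermediate (not isolated)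
23 | 1-[(2R,5S)-5-[(2R,5Z)-2-hydroxy-6-methyldeca-5,9-dien-2-yl]-2-methyloxolan-2-yl]prop-2-en-1-one | C=CC(=O)[C@@]1(C)CC[C@H](O1)[C@](C)(O)CC/C=C(/C)CCC=C | intermediate
24 | (1E,4R,7S,8R,11Z)-8-hydroxy-4,8,12-trimethyl-4,7-epoxycyclotetradeca-1,11-dien-3-one | O=C1/C=C/CC/C(C)=C\CC[C@@](C)(O)[C@@H]2CC[C@@]1(C)O2 | intermediate
25 | diallyl malonate | C=CCOC(=O)CC(=O)OCC=C | starting material
26 | diallyl 2-[(1R,4R,7S,8R,11Z)-8-hydroxy-4,8,12-trimethyl-3-oxo-4,7-epoxycyclotetradec-11-en-1-yl]propanedioate | O=C1C[C@H](C(C(=O)OCC=C)C(=O)OCC=C)CC/C(C)=C\CC[C@@](C)(O)[C@@H]2CC[C@@]1(C)O2 | intermediate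
27 | diallyl 2-[(1R,3S,4R,7S,8R,11Z)-3,8-dihydroxy-4,8,12-trimethyl-4,7-epoxycyclotetradec-11-en-1-yl]propanedioate | O[C@H]1C[C@H](C(C(=O)OCC=C)C(=O)OCC=C)CC/C(C)=C\CC[C@@](C)(O)[C@@H]2CC[C@@]1(C)O2 | intermediate
28 | diallyl 2-[(1R,3S,4R,7S,8R,11Z)-3-acetoxy-8-hydroxy-4,8,12-trimethyl-4,7-epoxycyclotetradec-11-en-1-yl]propanedioate | CC(=O)O[C@H]1C[C@H](C(C(=O)OCC=C)C(=O)OCC=C)CC/C(C)=C\CC[C@@](C)(O)[C@@H]2CC[C@@]1(C)O2 | intermediate
29 | diallyl 2-[(1R,3S,4R,7S,8R,11Z)-3-acetoxy-4,8,12-trimethyl-8-(triethylsilyloxy)-4,7-epoxycyclotetradec-11-en-1-yl]propanedioate | CC(=O)O[C@H]1C[C@H](C(C(=O)OCC=C)C(=O)OCC=C)CC/C(C)=C\CC[C@@](C)(O[Si](CC)(CC)CC)[C@@H]2CC[C@@]1(C)O2 | intermediate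
30 | diallyl 2-[(1R,3S,4R,7S,8R,11R,12S)-3-acetoxy-4,8,12-trimethyl-8-(triethylsilyloxy)-4,7:11,12-diepoxycyclotetradecan-1-yl]propanedioate | CC(=O)O[C@H]1C[C@H](C(C(=O)OCC=C)C(=O)OCC=C)CC[C@]3(C)O[C@@H]3CC[C@@](C)(O[Si](CC)(CC)CC)[C@@H]2CC[C@@]1(C)O2 | intermediate
31 | 2-[(1R,3S,4R,7S,8R,11R,12S)-3-acetoxy-4,8,12-trimethyl-8-(triethylsilyloxy)-4,7:11,12-diepoxycyclotetradecan-1-yl]propanedioic acid | CC(=O)O[C@H]1C[C@H](C(C(=O)O)C(=O)O)CC[C@]3(C)O[C@@H]3CC[C@@](C)(O[Si](CC)(CC)CC)[C@@H]2CC[C@@]1(C)O2 | intermediate (not isolated)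
32 | 15-carboxy-15,17-dihydro-11-O-deacetyl-8-O-triethylsilylquerciformolide C (α-carboxy ε-lactone, both C15 epimers) | OC(=O)C1C(=O)O[C@]2(C)CC[C@@H]1C[C@H](OC(C)=O)[C@@]1(C)CC[C@H](O1)[C@](C)(O[Si](CC)(CC)CC)CC[C@H]2O | intermediate
33 | 15-carboxy-15-(diethylaminomethyl)-15,17-dihydro-11-O-deacetyl-8-O-triethylsilylquerciformolide C | CCN(CC)CC1(C(O)=O)C(=O)O[C@]2(C)CC[C@@H]1C[C@H](OC(C)=O)[C@@]1(C)CC[C@H](O1)[C@](C)(O[Si](CC)(CC)CC)CC[C@H]2O | intermediate (not isolated)
34 | 11-O-deacetyl-8-O-triethylsilylquerciformolide C | C=C1C(=O)O[C@]2(C)CC[C@@H]1C[C@H](OC(C)=O)[C@@]1(C)CC[C@H](O1)[C@](C)(O[Si](CC)(CC)CC)CC[C@H]2O | intermediate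
35 | 8-O-triethylsilylquerciformolide C | C=C1C(=O)O[C@]2(C)CC[C@@H]1C[C@H](OC(C)=O)[C@@]1(C)CC[C@H](O1)[C@](C)(O[Si](CC)(CC)CC)CC[C@H]2OC(C)=O | intermediate
36 | querciformolide C | C=C1C(=O)O[C@]2(C)CC[C@@H]1C[C@H](OC(C)=O)[C@@]1(C)CC[C@H](O1)[C@](C)(O)CC[C@H]2OC(C)=O | target

**Step count and risks**
Total step count: 26. Longest linear sequence: 22 steps (steps 1–6 and 11–26, from methyl (R)-lactate); the bromide 15 is made in 4 steps (7–10) and joins at step 12.

Steps most likely to fail: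

1. Step 4 (the labelled step). What may go wrong: the carbene dimerises or inserts before the ester reaches the s-cis rotamer, or the ylide is trapped on both faces so that the relay from C3 is lost. Fallback (known chemistry; the same two bonds are made by a furan Diels–Alder reaction): it sets out from compound 6. Heating 6 with 2,3-dimethylfuran F1 in toluene should give the 7-oxanorbornene bis-sulfone F2. Na(Hg) then removes both sulfonyl groups to give the 7-oxanorbornadiene F3, and H2 with RhCl(PPh3)3 saturates only the disubstituted C5=C6 bond to give the 7-oxanorbornene F4. Ozonolysis in MeOH/NaHCO3 followed by Ac2O/Et3N cleaves the C3=C8 bond to the racemic cis keto ester F5, and LiBH(s-Bu)3 (Felkin–Anh addition) gives the racemic hydroxy ester F6. Candida antarctica lipase B with vinyl acetate acylates only the (1'R) enantiomer to the acetate F7, which is separated from the unreacted alcohol. Excess LiCH2SO2Ph (ester and acetate both cleaved) converts F7 into compound 17, where the route is rejoined.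

2. Step 18. What may go wrong: slow addition to the hindered β-alkyl macrocyclic enone and poor facial selectivity at C1 when the ring conformation opposes the catalyst. Fallback (C15 brought in as an alkenyl group by a rhodium-catalysed Hayashi–Miyaura 1,4-addition, which is strongly catalyst-controlled on E enones): it sets out from compound 24. With 2-(4,4,5,5-tetramethyl-1,3,2-dioxaborolan-2-yl)prop-2-en-1-ol, [RhCl(C2H4)2]2, (S)-BINAP and KOH in dioxane/H2O, 24 should give the allylic alcohol F8. TEMPO/PhI(OAc)2 in MeCN/H2O oxidises it to the acrylic acid F9, and allyl bromide/K2CO3 gives the allyl ester F10. The operations of steps 19 to 22 (Zn(BH4)2; Ac2O; Et3SiOTf; Shi epoxidation) then give in turn the C3 alcohol F11, the acetate F12, the silyl ether F13 and the epoxide F14. Pd(PPh3)4/pyrrolidine followed by CSA gives compound 34 directly, where the route is rejoined.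

3. Step 23. What may go wrong: the protonated trisubstituted epoxide rearranges by a 1,2-hydride shift or eliminates faster than the seven-membered ring closes. Fallback (the C12–O bond is made by acylating the tertiary alcohol instead of alkylating the acid): it sets out from compound 30. Aqueous acid (cat. HClO4, THF/H2O, 0 °C) opens the epoxide at the tertiary carbon with inversion to the 11,12-diol F15, and Ac2O/pyridine acetylates only the secondary C11 hydroxyl to give F16. Pd(PPh3)4/pyrrolidine then gives the malonic acid F17, and CH2O/Et2NH converts it by decarboxylative methylenation into the acrylic acid F18. Shiina macrolactonisation (2-methyl-6-nitrobenzoic anhydride, DMAP, toluene, 60 °C, high dilution) on the tertiary C12 hydroxyl gives compound 35, where the route is rejoined.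

**Further compounds**
F1 | step 4 | 2,3-dimethylfuran | Cc1occc1C
F2 | step 4 | 1,2-dimethyl-5,6-bis(phenylsulfonyl)-7-oxabicyclo[2.2.1]hept-2-ene (racemic, sulfonyl groups trans) | CC1=CC2OC1(C)C(S(=O)(=O)c1ccccc1)C2S(=O)(=O)c1ccccc1
F3 | step 4 | 1,2-dimethyl-7-oxabicyclo[2.2.1]hepta-2,5-diene (racemic) | CC1=CC2OC1(C)C=C2
F4 | step 4 | 1,2-dimethyl-7-oxabicyclo[2.2.1]hept-2-ene (racemic) | CC1=CC2OC1(C)CC2
F5 | step 4 | methyl (2S,5R)-5-acetyl-5-methyloxolane-2-carboxylate (racemate; one enantiomer drawn) | CC(=O)[C@@]1(C)CC[C@H](O1)C(=O)OC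
F6 | step 4 | methyl (2S,5R)-5-[(1R)-1-hydroxyethyl]-5-methyloxolane-2-carboxylate (racemate; one enantiomer drawn) | C[C@@H](O)[C@@]1(C)CC[C@H](O1)C(=O)OC
F7 | step 4 | methyl (2S,5R)-5-[(1R)-1-acetoxyethyl]-5-methyloxolane-2-carboxylate | C[C@@H](OC(C)=O)[C@@]1(C)CC[C@H](O1)C(=O)OC
F8 | step 18 | (1R,4R,7S,8R,11Z)-8-hydroxy-1-(3-hydroxyprop-1-en-2-yl)-4,8,12-trimethyl-4,7-epoxycyclotetradec-11-en-3-one | O=C1C[C@H](C(=C)CO)CC/C(C)=C\CC[C@@](C)(O)[C@@H]2CC[C@@]1(C)O2
F9 | step 18 | 2-[(1R,4R,7S,8R,11Z)-8-hydroxy-4,8,12-trimethyl-3-oxo-4,7-epoxycyclotetradec-11-en-1-yl]prop-2-enoic acid | O=C1C[C@H](C(=C)C(O)=O)CC/C(C)=C\CC[C@@](C)(O)[C@@H]2CC[C@@]1(C)O2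
F10 | step 18 | allyl 2-[(1R,4R,7S,8R,11Z)-8-hydroxy-4,8,12-trimethyl-3-oxo-4,7-epoxycyclotetradec-11-en-1-yl]prop-2-enoate | O=C1C[C@H](C(=C)C(=O)OCC=C)CC/C(C)=C\CC[C@@](C)(O)[C@@H]2CC[C@@]1(C)O2
F11 | step 18 | allyl 2-[(1R,3S,4R,7S,8R,11Z)-3,8-dihydroxy-4,8,12-trimethyl-4,7-epoxycyclotetradec-11-en-1-yl]prop-2-enoate | O[C@H]1C[C@H](C(=C)C(=O)OCC=C)CC/C(C)=C\CC[C@@](C)(O)[C@@H]2CC[C@@]1(C)O2
F12 | step 18 | allyl 2-[(1R,3S,4R,7S,8R,11Z)-3-acetoxy-8-hydroxy-4,8,12-trimethyl-4,7-epoxycyclotetradec-11-en-1-yl]prop-2-enoate | CC(=O)O[C@H]1C[C@H](C(=C)C(=O)OCC=C)CC/C(C)=C\CC[C@@](C)(O)[C@@H]2CC[C@@]1(C)O2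
F13 | step 18 | allyl 2-[(1R,3S,4R,7S,8R,11Z)-3-acetoxy-4,8,12-trimethyl-8-(triethylsilyloxy)-4,7-epoxycyclotetradec-11-en-1-yl]prop-2-enoate | CC(=O)O[C@H]1C[C@H](C(=C)C(=O)OCC=C)CC/C(C)=C\CC[C@@](C)(O[Si](CC)(CC)CC)[C@@H]2CC[C@@]1(C)O2
F14 | step 18 | allyl 2-[(1R,3S,4R,7S,8R,11R,12S)-3-acetoxy-4,8,12-trimethyl-8-(triethylsilyloxy)-4,7:11,12-diepoxycyclotetradecan-1-yl]prop-2-enoate | CC(=O)O[C@H]1C[C@H](C(=C)C(=O)OCC=C)CC[C@]3(C)O[C@@H]3CC[C@@](C)(O[Si](CC)(CC)CC)[C@@H]2CC[C@@]1(C)O2
F15 | step 23 | diallyl 2-[(1R,3S,4R,7S,8R,11R,12R)-3-acetoxy-11,12-dihydroxy-4,8,12-trimethyl-8-(triethylsilyloxy)-4,7-epoxycyclotetradecan-1-yl]propanedioate | CC(=O)O[C@H]1C[C@H](C(C(=O)OCC=C)C(=O)OCC=C)CC[C@@](C)(O)[C@H](O)CC[C@@](C)(O[Si](CC)(CC)CC)[C@@H]2CC[C@@]1(C)O2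
F16 | step 23 | diallyl 2-[(1R,3S,4R,7S,8R,11R,12R)-3,11-diacetoxy-12-hydroxy-4,8,12-trimethyl-8-(triethylsilyloxy)-4,7-epoxycyclotetradecan-1-yl]propanedioate | CC(=O)O[C@H]1C[C@H](C(C(=O)OCC=C)C(=O)OCC=C)CC[C@@](C)(O)[C@H](OC(C)=O)CC[C@@](C)(O[Si](CC)(CC)CC)[C@@H]2CC[C@@]1(C)O2
F17 | step 23 | 2-[(1R,3S,4R,7S,8R,11R,12R)-3,11-diacetoxy-12-hydroxy-4,8,12-trimethyl-8-(triethylsilyloxy)-4,7-epoxycyclotetradecan-1-yl]propanedioic acid | CC(=O)O[C@H]1C[C@H](C(C(=O)O)C(=O)O)CC[C@@](C)(O)[C@H](OC(C)=O)CC[C@@](C)(O[Si](CC)(CC)CC)[C@@H]2CC[C@@]1(C)O2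
F18 | step 23 | 2-[(1R,3S,4R,7S,8R,11R,12R)-3,11-diacetoxy-12-hydroxy-4,8,12-trimethyl-8-(triethylsilyloxy)-4,7-epoxycyclotetradecan-1-yl]prop-2-enoic acid | CC(=O)O[C@H]1C[C@H](C(=C)C(O)=O)CC[C@@](C)(O)[C@H](OC(C)=O)CC[C@@](C)(O[Si](CC)(CC)CC)[C@@H]2CC[C@@]1(C)O2
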